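The data are calculated on assumed constants, noise included.

The autumn run, charged with 0.13 M of starting material, and the midnight run, charged with 0.53 M, lose starting material at one pace: at 4.00 h, 34.9% and 32.4% remain. Yet at 15.0 h target stands at 34.1% in autumn and 70.0% in midnight, though steps of first order give equal percentages at any charge.

| flask | starting material | remark | time |
|---|---|---|---|
| autumn | 0.13 M | run made earlier |  |
| midnight | 0.53 M | run made earlier |  |
| red | 0.15 M |  | 30 h |
| violet | 0.25 M |  | 30 h |
| ochre | 0.45 M |  | 30 h |
| blue | 0.60 M |  | 30 h |
| teal | 0.30 M |  | 30 h |

| run | time / h | target / % | starting material / % |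
|---|---|---|---|
| autumn | 1.33 | 16.1 | 68.8 |
| autumn | 2.00 | 22.0 | 58.3 |
| autumn | 3.00 | 26.8 | 44.8 |
| autumn | 4.00 | 30.0 | 34.9 |
| autumn | 6.00 | 33.2 | 21.2 |
| autumn | 10.0 | 35.2 | 11.1 |
| autumn | 15.0 | 34.1 | 7.9 |
| midnight | 1.33 | 18.0 | 68.6 |
| midnight | 2.00 | 24.6 | 59.5 |
| midnight | 3.00 | 36.1 | 42.6 |
| midnight | 4.00 | 42.4 | 32.4 |
| midnight | 6.00 | 51.4 | 20.3 |
| midnight | 10.0 | 62.4 | 8.7 |
| midnight | 15.0 | 70.0 | 3.3 |

(readings scatter by 1 percentage point)

- the flasks put in order of amount of target, in percent of the starting material charged, best first, at 30 h (red / violet / ochre / blue / teal)
- the amount of target, in percent of the starting material charged of the flask you put first, at 30 h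
- the amount of target, in percent of the starting material charged of the flask you put last, at 30 h

- for target the crystals are counted in
- as a solid, counted per litre of solution: crystals
- what was read earlier has a scatter of 1 percentage point, one standard deviation
- what may be going on: starting material <-> target; starting material <-> isomer of the product; target <-> isomer of the product; target -> over-reaction product; crystals <-> target

Crystals can clear this up. Suppose dissolved target stands at one fixed level (its solubility) beside crystals, with starting material and isomer of the product in balance with it. What is not target is then a fixed concentration at any charge. Call it the held load H, the concentration of everything not target. Autumn's last reading gives H = 85.7 mM, and its reading before gives 84.2 mM. These two readings of target differ by 1.1 percentage points, about their scatter of 1 point, so they cannot show whether H is still moving, and H is used here as a reading that may yet rise. The ceiling of target is then the whole charge less H, as a percentage of the charge.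

Midnight's ceiling is 83.8%. The run lies 21 points under it at 10.0 h and 14 points under it at 15.0 h, so the gap has a half-life of 7.92 h. Counting 1.89 half-lives on to 30 h leaves 3.7 points. Taking that gap for each flask, this reckoning orders the flasks by charge, with blue at 82.0% and red at 39.2%.

The forecast gives blue > ochre > teal > violet > red, with 80% first and 29% last, holding that “Violet and red probably stay crystal-free”. Its figure for red is a straight line through autumn's last two readings.

The simulation gives blue > ochre > teal > violet > red, with 79.8% for blue and 36.9% for red.

    starting material ⇌ target (K = 3.00, k = 4.90 × 10⁻⁵ s⁻¹)
    starting material ⇌ isomer of the product (K = 8.80, k = 3.00 × 10⁻⁵ s⁻¹)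
    target ⇌ isomer of the product (k = 5.70 × 10⁻⁵ s⁻¹)
    target → over-reaction product (k = 5.50 × 10⁻⁷ s⁻¹)
    crystals ⇌ target, rate k5*(cs5 - [target]) while solid is left; crystals form when [target] > cs5 (solubility = 29.0 mM, k = 0.00370 s⁻¹)

Red holds 17.6% of its charge as crystals at 30.0 h. Blue ends 5.9 points under its ceiling and red 6 points, against the counted 3.7 points. A neighbour charged with 1.5 M has a ceiling of 94.3%, which the counted gap brings to 90.6%, and it reaches 88.4%. Two things act together in blue, the saturation of target at 29 mM and the way back from isomer of the product to target. From 79.8%, target falls to 23.0% without the saturation and to 36.5% without the way back.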